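## Retrosynthetic overview

1. The oxirane is made last: reagent-controlled epoxidation of the Z-C7=C8 alkene of the macrocyclic triene acetate 20.
2. The 14-membered carbocycle is closed at C2–C3 by an intramolecular Pd-catalysed γ-alkenylation of the butenolide (as its silyloxyfuran) with the C3 alkenyl bromide (new; sets C2).
3. C12–C13 and C14–C1 are made together by a Pd-induced 1,2-boronate shift (conjunctive coupling) of an alkenyl/vinyl borate with the tetronate triflate 12; this sets C13.
4. The C3–C12 chain comes from propyne carbocupration (Z-C7=C8), alkyne carboalumination (E-C3=C4) and alkyne protoboration (E-C11=C12).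
5. Ring order: butenolide (bought as 3-methyltetronic acid) → carbocycle (step 6) → oxirane (step 8).

Numbering: cembrane numbering is used for the C20 skeleton. C1 is the butenolide β-carbon, C2 the lactone O–CH, C3=C4(C18), C7–C8(C19) the oxirane, C11=C12(C20), C13 the CH–OAc carbon, C14 the CH2, C15(C17) the lactone α-carbon and C16 the C=O.

Assumption: 3-methyltetronic acid and (4-iodobut-1-yn-1-yl)trimethylsilane are taken as catalogue compounds, and both antipodes of MandyPhos, DTBM-SEGPHOS and the Shi ketone as purchasable.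

## Route

Step 1
Reactants: 1 5-bromopent-2-yne; 2 propyne; 3 (4-iodobut-1-yn-1-yl)trimethylsilane
Product: 7 (Z)-6-methylundec-5-ene-1,9-diyne, via Grignard reagent 4 (not isolated), via alkenylcopper 5 (not isolated), via silyl enediyne 6 (not isolated)
Conditions: Mg, THF, 35 °C; CuBr·SMe2 (1.0 equiv), Et2O/SMe2, −45 °C; 2, −25 °C, 2 h; 3, HMPA, P(OEt)3, THF, −30 → 20 °C; NH4Cl wash, then K2CO3, MeOH, 23 °C
Reagents that add atoms: none
Why: Normant syn-carbocupration of propyne puts the pentynyl group and copper cis, alkylation of the alkenylcopper with retention fixes the Z-trisubstituted C7=C8 alkene, and carbonate methanolysis frees the terminal alkyne.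

Step 2
Reactants: 7 (Z)-6-methylundec-5-ene-1,9-diyne
Product: 9 (1E,5Z)-1-bromo-2,6-dimethylundeca-1,5-dien-9-yne, via alkenylalane 8 (not isolated)
Conditions: AlMe3 (2.5 equiv), Cp2ZrCl2 (0.25 equiv), H2O (0.5 equiv), CH2Cl2, −25 °C; then NBS (1.05 equiv), THF, −25 → 0 °C
Reagents that add atoms: trimethylaluminium, C[Al](C)C; N-bromosuccinimide, O=C1CCC(=O)N1Br
Why: Negishi zirconium-catalysed syn-carboalumination (water-accelerated Wipf variant) reacts only at the terminal alkyne, and bromodealumination with retention gives the E-2-methylalkenyl bromide (C3=C4, C18 installed); the internal alkyne and the trisubstituted alkene react far more slowly.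

Step 3
Reactants: 9 (1E,5Z)-1-bromo-2,6-dimethylundeca-1,5-dien-9-yne
Product: 10 2-[(2Z,6Z,10E)-11-bromo-6,10-dimethylundeca-2,6,10-trien-2-yl]-4,4,5,5-tetramethyl-1,3,2-dioxaborolane
Conditions: B2pin2 (1.1 equiv), (SIPr)CuCl (5 mol %; SIPr = 1,3-bis(2,6-diisopropylphenyl)imidazolidin-2-ylidene), NaOt-Bu (10 mol %), MeOH (2 equiv), THF, 23 °C
Reagents that add atoms: bis(pinacolato)diboron, CC1(C)OB(OC1(C)C)B1OC(C)(C)C(C)(C)O1
Why: Copper-catalysed syn-protoboration (borylcupration, then methanolysis) places boron on the less hindered methyl-bearing alkyne carbon (C12) and fixes the C11=C12 geometry, leaving the alkenyl bromide and the alkenes untouched.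

Step 4
Reactants: 11 3-methyltetronic acid (4-hydroxy-3-methylfuran-2(5H)-one)
Product: 12 4-methyl-5-oxo-2,5-dihydrofuran-3-yl trifluoromethanesulfonate
Conditions: Tf2O (1.1 equiv), i-Pr2NEt (1.2 equiv), CH2Cl2, −78 °C
Reagents that add atoms: triflic anhydride, O=S(=O)(OS(=O)(=O)C(F)(F)F)C(F)(F)F
Why: O-sulfonylation of the vinylogous acid gives the activated vinylogous acyl triflate that serves as the C1 electrophile.

Step 5
Reactants: 10 2-[(2Z,6Z,10E)-11-bromo-6,10-dimethylundeca-2,6,10-trien-2-yl]-4,4,5,5-tetramethyl-1,3,2-dioxaborolane; 12 4-methyl-5-oxo-2,5-dihydrofuran-3-yl trifluoromethanesulfonate; 13 vinylmagnesium bromide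
Product: 16 4-[(2R,3E,7Z,11E)-12-bromo-2-hydroxy-3,7,11-trimethyldodeca-3,7,11-trien-1-yl]-3-methylfuran-2(5H)-one, via bis(alkenyl)borate 14 (not isolated), via allylic boronate 15 (not isolated)
Conditions: 13 (1.05 equiv), THF, 0 → 23 °C; NaOTf (2 equiv), Pd(OAc)2 (2 mol %), (Sp,Sp)-MandyPhos (2.4 mol %), 12 (1.15 equiv), THF/DMSO, 40 °C; then 30% H2O2, pH 7 phosphate buffer, 0 → 23 °C
Reagents that add atoms: hydrogen peroxide, OO
Why: Morken conjunctive cross-coupling: zerovalent palladium inserts into the activated triflate (much faster than into the hindered alkenyl bromide), the alkenylpalladium binds the vinyl group of borate 14 and triggers the 1,2-shift of the trisubstituted alkenyl group from boron to carbon (C12–C13) with C14–C1 reductive elimination; the MandyPhos antipode is chosen to give 13R (to be confirmed by Mosher analysis; the other antipode is used if the sense is opposite), and B→O oxidation proceeds with retention.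

Step 6
Reactants: 16 4-[(2R,3E,7Z,11E)-12-bromo-2-hydroxy-3,7,11-trimethyldodeca-3,7,11-trien-1-yl]-3-methylfuran-2(5H)-one
Product: 19 (2R,13R)-13-hydroxycembra-1(15),3E,7Z,11E-tetraen-16,2-olide, via bis-silyl furan 17 (not isolated), via macrocyclic silyl ether 18 (not isolated)
Conditions: TMSOTf (2.3 equiv), Et3N (3 equiv), CH2Cl2, 0 °C; then slow addition (12 h) to Pd2(dba)3 (5 mol %), DTBM-SEGPHOS (12 mol %, antipode that gives 2R), ZnF2 (0.6 equiv), DMF/toluene, 2 mM, 70 °C; citric acid, MeOH work-up
Reagents that add atoms: none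
Why: Proposed new method: ring-closing, ligand-controlled palladium-catalysed γ-alkenylation of a butenolide — zerovalent palladium inserts into the C3–Br bond, ZnF2 converts the silyloxyfuran of 17 into a zinc dienolate that transmetallates, and C–C reductive elimination occurs at the γ-carbon (the α-carbon is fully substituted and γ-attack restores the conjugated lactone) on the dienolate face selected by the chiral bisphosphine, which sets 2R (ligand antipode fixed by screening both; C13 is remote) while closing the 14-membered ring under high dilution with retention of the E-alkenyl geometry; fluoride activation instead of an alkoxide base keeps the new doubly allylic C2–H from being removed; the closest known reactions are the intermolecular Buchwald γ-arylation of butenolides, the Hartwig ZnF2-promoted arylation of silyl ketene acetals and asymmetric enolate alkenylation.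

Step 7
Reactants: 19 (2R,13R)-13-hydroxycembra-1(15),3E,7Z,11E-tetraen-16,2-olide
Product: 20 (2R,13R)-13-acetoxycembra-1(15),3E,7Z,11E-tetraen-16,2-olide
Conditions: Ac2O (1.5 equiv), pyridine, DMAP (5 mol %), CH2Cl2, 0 °C
Reagents that add atoms: acetic anhydride, CC(=O)OC(C)=O
Why: DMAP-catalysed acylation of the secondary allylic alcohol touches no stereocentre, and the acetate is installed only after the palladium step so that no allylic acetate is exposed to zerovalent palladium.

Step 8
Reactants: 20 (2R,13R)-13-acetoxycembra-1(15),3E,7Z,11E-tetraen-16,2-olide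
Product: 21 (2R,7S,8R,13R)-13-acetoxy-7,8-epoxycembra-1(15),3E,11E-trien-16,2-olide (CNP0302675.1)
Conditions: L-fructose-derived Shi ketone (0.5 equiv), Oxone (2KHSO5·KHSO4·K2SO4, 1.3 equiv), K2CO3, Bu4NHSO4, MeCN/DMM/aq Na2B4O7–Na2EDTA buffer, −5 °C, 90 min
Reagents that add atoms: potassium peroxymonosulfate (KHSO5), [K+].OOS(=O)(=O)[O-]
Why: Shi asymmetric epoxidation: the chiral dioxirane attacks the most electron-rich alkene (C7=C8; the other two are deactivated by allylic acyloxy groups) through the spiro transition state with retention of the Z geometry, and the L-fructose-derived ketone is predicted, by analogy with 1-substituted cycloalkenes, to give the 7S,8R cis-epoxide.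

## Compound list

1 | 5-bromopent-2-yne | CC#CCCBr | starting material
2 | propyne | CC#C | starting material
3 | (4-iodobut-1-yn-1-yl)trimethylsilane | C[Si](C)(C)C#CCCI | starting material
4 | pent-3-yn-1-ylmagnesium bromide | CC#CCC[Mg]Br | intermediate
5 | [(1Z)-2-methylhept-1-en-5-yn-1-yl]copper (MgBr2 complex) | CC#CCC/C(C)=C\[Cu] | intermediate
6 | trimethyl[(5Z)-6-methylundec-5-ene-1,9-diyn-1-yl]silane | C[Si](C)(C)C#CCC/C=C(/C)CCC#CC | intermediate
7 | (Z)-6-methylundec-5-ene-1,9-diyne | C#CCC/C=C(/C)CCC#CC | intermediate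
8 | dimethyl[(1E,5Z)-2,6-dimethylundeca-1,5-dien-9-yn-1-yl]alane | C[Al](C)/C=C(\C)CC/C=C(/C)CCC#CC | intermediate
9 | (1E,5Z)-1-bromo-2,6-dimethylundeca-1,5-dien-9-yne | Br/C=C(\C)CC/C=C(/C)CCC#CC | intermediate
10 | 2-[(2Z,6Z,10E)-11-bromo-6,10-dimethylundeca-2,6,10-trien-2-yl]-4,4,5,5-tetramethyl-1,3,2-dioxaborolane | Br/C=C(\C)CC/C=C(/C)CC/C=C(\C)B1OC(C)(C)C(C)(C)O1 | intermediate
11 | 3-methyltetronic acid (4-hydroxy-3-methylfuran-2(5H)-one) | CC1=C(O)COC1=O | starting material
12 | 4-methyl-5-oxo-2,5-dihydrofuran-3-yl trifluoromethanesulfonate | CC1=C(OS(=O)(=O)C(F)(F)F)COC1=O | intermediate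
13 | vinylmagnesium bromide | C=C[Mg]Br | starting material
14 | bromomagnesium [(2Z,6Z,10E)-11-bromo-6,10-dimethylundeca-2,6,10-trien-2-yl](vinyl)(pinacolato)borate | Br/C=C(\C)CC/C=C(/C)CC/C=C(\C)[B-]1(C=C)OC(C)(C)C(C)(C)O1.[Mg+]Br | intermediate
15 | 4-[(2R,3E,7Z,11E)-12-bromo-3,7,11-trimethyl-2-(4,4,5,5-tetramethyl-1,3,2-dioxaborolan-2-yl)dodeca-3,7,11-trien-1-yl]-3-methylfuran-2(5H)-one | Br/C=C(\C)CC/C=C(/C)CC/C=C(\C)[C@H](B1OC(C)(C)C(C)(C)O1)CC1=C(C)C(=O)OC1 | intermediate
16 | 4-[(2R,3E,7Z,11E)-12-bromo-2-hydroxy-3,7,11-trimethyldodeca-3,7,11-trien-1-yl]-3-methylfuran-2(5H)-one | Br/C=C(\C)CC/C=C(/C)CC/C=C(\C)[C@H](O)CC1=C(C)C(=O)OC1 | intermediate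
17 | {4-[(2R,3E,7Z,11E)-12-bromo-3,7,11-trimethyl-2-(trimethylsilyloxy)dodeca-3,7,11-trien-1-yl]-3-methylfuran-2-yl}oxy(trimethyl)silane | Br/C=C(\C)CC/C=C(/C)CC/C=C(\C)[C@H](O[Si](C)(C)C)CC1=COC(O[Si](C)(C)C)=C1C | intermediate
18 | (2R,13R)-13-(trimethylsilyloxy)cembra-1(15),3E,7Z,11E-tetraen-16,2-olide | C[Si](C)(C)O[C@@H]1CC2=C(C)C(=O)O[C@@H]2/C=C(\C)CC/C=C(/C)CC/C=C/1C | intermediate
19 | (2R,13R)-13-hydroxycembra-1(15),3E,7Z,11E-tetraen-16,2-olide | O[C@@H]1CC2=C(C)C(=O)O[C@@H]2/C=C(\C)CC/C=C(/C)CC/C=C/1C | intermediate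
20 | (2R,13R)-13-acetoxycembra-1(15),3E,7Z,11E-tetraen-16,2-olide | CC(=O)O[C@@H]1CC2=C(C)C(=O)O[C@@H]2/C=C(\C)CC/C=C(/C)CC/C=C/1C | intermediate
21 | (2R,7S,8R,13R)-13-acetoxy-7,8-epoxycembra-1(15),3E,11E-trien-16,2-olide | CC(=O)O[C@@H]1CC2=C(C)C(=O)O[C@@H]2/C=C(\C)CC[C@@H]2O[C@]2(C)CC/C=C/1C | target

## Step count and risks

Total step count: 8. Longest linear sequence: 7 (steps 1, 2, 3, 5, 6, 7, 8; step 4 is a one-step branch).

Steps most likely to fail:

**Step 6 (the proposed new macrocyclisation).** It may give oligomers, α-coupling, poor control at C2, or palladium ionisation of the doubly allylic lactone C–O bond of the product. The fallback uses known chemistry with reversed polarity (alkenyl nucleophile onto a C2 aldehyde); it sets out from 16 and comes back at 19. Compound 16 is silylated as in step 6 to 17, and the silyloxyfuran is oxidised with dimethyldioxirane (acetone/CH2Cl2, −78 °C, citric acid work-up) to 4-[(2R,3E,7Z,11E)-12-bromo-2-hydroxy-3,7,11-trimethyldodeca-3,7,11-trien-1-yl]-5-hydroxy-3-methylfuran-2(5H)-one F1. Diazomethane (Et2O, 0 °C) opens this pseudo-acid to the open-chain methyl (2Z,5R,6E,10Z,14E)-15-bromo-3-formyl-5-hydroxy-2,6,10,14-tetramethylpentadeca-2,6,10,14-tetraenoate F2. Nozaki–Hiyama–Kishi macrocyclisation (CrCl2 in excess, NiCl2 catalytic, DMSO/THF, 2 mM, 40 °C) then adds the alkenylchromium to the aldehyde, and the alkoxide lactonises onto the methyl ester to give 19. The C2 epimers are separated, or the Kishi chiral sulfonamide ligand is added if control is needed.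

**Step 3 (regioselectivity of protoboration).** The 2-alkyne is sterically almost unbiased, so the C11-boryl isomer may form in quantity. The fallback replaces kinetic borylcupration by thermodynamically controlled hydrozirconation; it sets out from 9 and comes back at 10. Cp2Zr(H)Cl (2.2 equiv, THF, 40 °C) equilibrates the alkenylzirconocenes to the less hindered methyl-bearing carbon, and I2 then gives (1E,5Z,9E)-1-bromo-10-iodo-2,6-dimethylundeca-1,5,9-triene F3. Iodine–lithium exchange (t-BuLi, 2.0 equiv, Et2O, −100 °C; much faster than exchange of the alkenyl bromide) and trapping with 2-isopropoxy-4,4,5,5-tetramethyl-1,3,2-dioxaborolane give 10.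

**Step 8 (site and face selectivity of epoxidation).** The peripheral-attack bias of the macrocycle may override the catalyst, or C11=C12 may compete. The fallback delivers oxygen to the face opposite to the one an electrophile attacks; it sets out from 20 and comes back at 21. NBS in THF/H2O at 0 °C forms the bromohydrin at the most electron-rich alkene by anti addition, giving (2R,7R,8R,13R)-13-acetoxy-7-bromo-8-hydroxycembra-1(15),3E,11E-trien-16,2-olide F4. Anhydrous K2CO3 in acetone at 23 °C closes the oxirane with inversion at C7 to give 21; any diastereomer formed from attack on the other face is removed by chromatography.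

Further compounds
F1 | step 6 | 4-[(2R,3E,7Z,11E)-12-bromo-2-hydroxy-3,7,11-trimethyldodeca-3,7,11-trien-1-yl]-5-hydroxy-3-methylfuran-2(5H)-one (C5 epimers) | Br/C=C(\C)CC/C=C(/C)CC/C=C(\C)[C@H](O)CC1=C(C)C(=O)OC1O
F2 | step 6 | methyl (2Z,5R,6E,10Z,14E)-15-bromo-3-formyl-5-hydroxy-2,6,10,14-tetramethylpentadeca-2,6,10,14-tetraenoate | Br/C=C(\C)CC/C=C(/C)CC/C=C(\C)[C@H](O)C/C(C=O)=C(\C)C(=O)OC
F3 | step 3 | (1E,5Z,9E)-1-bromo-10-iodo-2,6-dimethylundeca-1,5,9-triene | Br/C=C(\C)CC/C=C(/C)CC/C=C(\C)I
F4 | step 8 | (2R,7R,8R,13R)-13-acetoxy-7-bromo-8-hydroxycembra-1(15),3E,11E-trien-16,2-olide | CC(=O)O[C@@H]1CC2=C(C)C(=O)O[C@@H]2/C=C(\C)CC[C@@H](Br)[C@](C)(O)CC/C=C/1C
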